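The target is cut at the aryl ester bond O4–C1'(=O) and at the C2'–C3' bond of the 3-acetoxybutanoyl chain. The key step exploits the single CH2 (C2') between the ester carbonyl C1' and the acetoxy-bearing stereocentre C3' on the O4 substituent of the benzene ring. A light-driven Wolff rearrangement of the lactate-derived diazoketone (S)-CH3CH(OAc)COCHN2 turns the diazo carbon into C2' with retention at C3', and the resulting ketene acylates the C4 phenol under neutral conditions, without base or coupling agent. The phenol partner, methyl (E)-4-hydroxy-3-prenylcinnamate, comes from an aromatic Claisen rearrangement of the 1,1-dimethylallyl ether of methyl p-coumarate.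

Key step: step 9

Assumption: crystalline, anhydrous L-lactic acid is used rather than the aqueous syrup, whose water and oligomers would consume acetyl chloride. All cinnamates are handled in amber glassware.

Step 1
Reactants: 1 p-coumaric acid, (E)-3-(4-hydroxyphenyl)prop-2-enoic acid
Product: 2 methyl p-coumarate, methyl (E)-3-(4-hydroxyphenyl)prop-2-enoate
Conditions: MeOH, H2SO4 (cat.), reflux; NaHCO3 wash
Reagents that add atoms: methanol, CO
Why: Fischer esterification in excess methanol should convert only the carboxylic acid, since the phenol and the E alkene are inert to dilute acid in methanol.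

Step 2
Reactants: 3 2-methylbut-3-yn-2-ol
Product: 5 methyl 2-methylbut-3-yn-2-yl carbonate, via lithium 2-methylbut-3-yn-2-olate 4 (not isolated)
Conditions: n-BuLi (1.0 equiv), THF, −78 °C; then ClCO2Me, −78 to 0 °C
Reagents that add atoms: methyl chloroformate, COC(Cl)=O
Why: O-acylation of a lithium alkoxide by a chloroformate, in which one equivalent of n-BuLi removes the O–H proton in preference to the alkyne C–H and the hindered tertiary alkoxide is then acylated cleanly.

Step 3
Reactants: 2 methyl p-coumarate; 5 methyl 2-methylbut-3-yn-2-yl carbonate
Product: 6 methyl (E)-3-[4-(2-methylbut-3-yn-2-yloxy)phenyl]prop-2-enoate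
Conditions: CuCl2·2H2O (1 mol%), DBU (1.3 equiv), MeCN, −5 to 0 °C
Reagents that add atoms: none
Why: Copper-catalysed propargylic substitution, in which the copper-bound terminal alkyne ionises the tertiary carbonate and the phenoxide is captured at the tertiary carbon, so the hindered aryl ether forms where direct SN2 displacement is impossible; electron-poor phenols are good partners in this reaction.

Step 4
Reactants: 6 methyl (E)-3-[4-(2-methylbut-3-yn-2-yloxy)phenyl]prop-2-enoate
Product: 7 methyl (E)-3-[4-(2-methylbut-3-en-2-yloxy)phenyl]prop-2-enoate
Conditions: H2 (1 atm, stopped after 1.0 equiv uptake), Pd/CaCO3 poisoned with Pb(OAc)2 (Lindlar catalyst), quinoline, EtOAc, rt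
Reagents that add atoms: none
Why: Lindlar semihydrogenation, in which the terminal alkyne binds to the poisoned palladium surface far more strongly than the conjugated disubstituted cinnamate alkene, so measured hydrogen uptake should stop at the vinyl ether.

Step 5
Reactants: 7 methyl (E)-3-[4-(2-methylbut-3-en-2-yloxy)phenyl]prop-2-enoate
Product: 9 methyl (E)-3-[4-hydroxy-3-(3-methylbut-2-enyl)phenyl]prop-2-enoate, via ortho-prenyl cyclohexadienone 8 (not isolated)
Conditions: degassed o-xylene, 130 °C, Ar, base-washed flask; flash chromatography (the phenol is purified, not used crude)
Reagents that add atoms: none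
Why: Aromatic Claisen rearrangement, a [3,3] sigmatropic shift that joins the vinyl CH2 terminus to an ortho carbon to give dienone 8, which tautomerises to the phenol; C3 and C5 are equivalent and the para position is blocked, so a single regioisomer is expected, and the gem-dimethyl group lets the shift run at a temperature the E cinnamate tolerates.

Step 6
Reactants: 10 L-lactic acid, (S)-2-hydroxypropanoic acid
Product: 11 (S)-2-acetoxypropanoic acid
Conditions: AcCl (2.5 equiv), neat, 0 °C to rt; volatiles removed in vacuo
Reagents that add atoms: acetyl chloride, CC(Cl)=O
Why: O-acetylation of the secondary alcohol by an acyl chloride under acidic, base-free conditions, which breaks no bond at C2 and therefore keeps the S configuration.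

Step 7
Reactants: 11 (S)-2-acetoxypropanoic acid
Product: 12 (S)-2-acetoxypropanoyl chloride
Conditions: SOCl2 (1.5 equiv), neat, 50 °C, no amine; distillation under reduced pressure
Reagents that add atoms: thionyl chloride, O=S(Cl)Cl
Why: Conversion of a carboxylic acid into its chloride with SOCl2, where the absence of any tertiary amine prevents ketene formation from the alpha C–H, so the stereocentre should not racemise.

Step 8
Reactants: 12 (S)-2-acetoxypropanoyl chloride; 13 trimethylsilyldiazomethane
Product: 14 (S)-3-acetoxy-1-diazobutan-2-one
Conditions: TMSCHN2 (2.2 equiv, hexanes solution), MeCN/THF 1:1, 0 °C to rt, dark; concentrated below 25 °C, rapid chromatography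
Reagents that add atoms: none
Why: C-acylation of the diazoalkane by the acid chloride (first stage of the Arndt–Eistert sequence), in which chloride removes the silyl group as Me3SiCl; the surplus diazo reagent scavenges traces of HCl that would otherwise give the chloromethyl ketone, and without amine base the alpha centre is not epimerised.

Step 9
Reactants: 9 methyl (E)-3-[4-hydroxy-3-(3-methylbut-2-enyl)phenyl]prop-2-enoate; 14 (S)-3-acetoxy-1-diazobutan-2-one
Product: 16 methyl (E)-3-[4-[(3S)-3-acetoxybutanoyl]oxy-3-(3-methylbut-2-enyl)phenyl]prop-2-enoate, via acetoxy ketene 15 (not isolated)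
Conditions: 427 nm LED, dry degassed CH2Cl2, rt (fan cooling), Ar; 14 (1.8 equiv) added by syringe pump to 9 (0.3 M); no base, no acid, no metal
Reagents that add atoms: none
Why: Excitation of the weak long-wavelength band of 14 expels N2 with concerted 1,2-shift of the CH(OAc)CH3 group from the carbonyl carbon to the diazo carbon (Wolff rearrangement), and the phenol O–H of 9 then adds across the C=C of ketene 15 to give the aryl ester. The closest known reaction type is the photochemical Arndt–Eistert homologation with capture of the ketene by an alcohol or phenol. No ring is closed and no new stereocentre is made: C3' migrates with retention, as is general for the Wolff shift, so the lactate centre arrives unchanged and stays S because CH2C(=O)OAr still ranks between the acetoxy oxygen and CH3. The step needs ketene O-acylation to win over carbene O–H insertion, cyclopropanation of the prenyl alkene, loss of acetic acid to a crotonate and E/Z isomerisation of the cinnamate. This is secured by the concerted rearrangement of the s-Z conformer without any metal carbene, by the absence of base and acid, and by a wavelength that only the diazoketone absorbs. Slow addition of 14 to concentrated 9 keeps the ketene concentration low, so capture by the hindered phenol should outrun ketene dimerisation.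

Compound list
1 | p-coumaric acid, (E)-3-(4-hydroxyphenyl)prop-2-enoic acid | O=C(O)/C=C/c1ccc(O)cc1 | starting material
2 | methyl p-coumarate, methyl (E)-3-(4-hydroxyphenyl)prop-2-enoate | COC(=O)/C=C/c1ccc(O)cc1 | intermediate
3 | 2-methylbut-3-yn-2-ol | C#CC(C)(C)O | starting material
4 | lithium 2-methylbut-3-yn-2-olate | C#CC(C)(C)[O-].[Li+] | intermediate (not isolated)
5 | methyl 2-methylbut-3-yn-2-yl carbonate | C#CC(C)(C)OC(=O)OC | intermediate
6 | methyl (E)-3-[4-(2-methylbut-3-yn-2-yloxy)phenyl]prop-2-enoate | COC(=O)/C=C/c1ccc(OC(C)(C)C#C)cc1 | intermediate
7 | methyl (E)-3-[4-(2-methylbut-3-en-2-yloxy)phenyl]prop-2-enoate | COC(=O)/C=C/c1ccc(OC(C)(C)C=C)cc1 | intermediate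
8 | ortho-prenyl cyclohexadienone, methyl (E)-3-[3-(3-methylbut-2-enyl)-4-oxocyclohexa-1,5-dien-1-yl]prop-2-enoate (racemic at ring C3) | COC(=O)/C=C/C1=CC(CC=C(C)C)C(=O)C=C1 | intermediate (not isolated)
9 | methyl (E)-3-[4-hydroxy-3-(3-methylbut-2-enyl)phenyl]prop-2-enoate | COC(=O)/C=C/c1ccc(O)c(CC=C(C)C)c1 | intermediate
10 | L-lactic acid, (S)-2-hydroxypropanoic acid | C[C@H](O)C(=O)O | starting material
11 | (S)-2-acetoxypropanoic acid | C[C@H](OC(C)=O)C(=O)O | intermediate
12 | (S)-2-acetoxypropanoyl chloride | C[C@H](OC(C)=O)C(Cl)=O | intermediate
13 | trimethylsilyldiazomethane | C[Si](C)(C)C=[N+]=[N-] | starting material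
14 | (S)-3-acetoxy-1-diazobutan-2-one | C[C@H](OC(C)=O)C(=O)C=[N+]=[N-] | intermediate
15 | acetoxy ketene, (S)-3-acetoxybut-1-en-1-one | C[C@H](OC(C)=O)C=C=O | intermediate (not isolated)
16 | CNP0290147.1, methyl (E)-3-[4-[(3S)-3-acetoxybutanoyl]oxy-3-(3-methylbut-2-enyl)phenyl]prop-2-enoate | COC(=O)/C=C/c1ccc(OC(=O)C[C@H](C)OC(C)=O)c(CC=C(C)C)c1 | target

Total step count: 9. Longest linear sequence: 5 steps (steps 1, 3, 4, 5 and 9, from 1 to 16). The lactate branch (steps 6, 7, 8, 9) has 4 steps.

Steps most likely to fail

Step 9. The ortho-substituted, electron-poor phenol may acylate too slowly, so the ketene dimerises or adds to unreacted diazoketone. Acetic acid may also be lost by beta-elimination at the ketene stage, and the cinnamate may isomerise through energy transfer. The fallback separates homologation from ester formation. It sets out from 14 and 9 and comes back at 16. Compound 14 is irradiated (427 nm LED) in THF/water, where water traps ketene 15 quickly, to give (S)-3-acetoxybutanoic acid F1. This is converted with (COCl)2 and catalytic DMF in CH2Cl2 into (S)-3-acetoxybutanoyl chloride F2. Phenol 9 is then acylated with F2 and pyridine in CH2Cl2 at −20 °C; pyridine is too weak a base to drive elimination of acetate at this temperature.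

Step 5. The tertiary allylic ether may ionise and fragment back to 2 with loss of isoprene, or adventitious acid may cyclise the product onto the prenyl alkene to a chroman. The fallback is a direct ortho C-prenylation. It sets out from 2 and comes back at 9. Compound 2 is deprotonated with NaH in toluene to sodium 4-[(E)-3-methoxy-3-oxoprop-1-enyl]phenolate F3, and this tight ion pair is alkylated with prenyl bromide (1-bromo-3-methylbut-2-ene) in toluene at rt. In a non-polar solvent, alkylation should be directed to the ortho carbon, and any O-prenyl ether formed is separated by chromatography.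

Step 3. The tertiary carbonate may eliminate to the enyne or substitution at the tertiary centre may stall, and over-reduction in step 4 would further erode material. The fallback is a Tsuji–Trost decarboxylative O-allylation that bypasses both steps. It sets out from 2 and comes back at 7. Compound 2 is treated with bought tert-butyl 2-methylbut-3-en-2-yl carbonate and Pd(PPh3)4 (zerovalent palladium) in THF at 0 °C. The phenoxide attacks the more substituted terminus of the 1,1-dimethylallyl palladium complex under kinetic control, giving the branched ether directly. No compound outside the list is made (F0).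

Further compounds
F1 | step 9 | (S)-3-acetoxybutanoic acid | C[C@H](OC(C)=O)CC(=O)O
F2 | step 9 | (S)-3-acetoxybutanoyl chloride | C[C@H](OC(C)=O)CC(Cl)=O
F3 | step 5 | sodium 4-[(E)-3-methoxy-3-oxoprop-1-enyl]phenolate | COC(=O)/C=C/c1ccc([O-])cc1.[Na+]
F0 | step 3 | none | none
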